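Slowness was my first worry, and I wanted to know which kind each flask had: a round too slow for the hour, or an enzyme too short-lived for the round.

in all of them: starting material 0.11 M; second substrate 0.220 M; free enzyme 11 µM; time 1.0 h
- Sunday's: temperature 20 °C
- Monday's: temperature 5 °C

    second complex → free enzyme + target (k1 = 2.98 /s, Ea1 = 69.0 kJ/mol)
    starting material + free enzyme ⇌ first complex (K2 = 2.99 /M, k2 = 354 /M/s, Ea2 = 41.0 kJ/mol, ΔH2 = 1.00 kJ/mol)
    second substrate + loaded enzyme ⇌ second complex (K3 = 6.03 /M, k3 = 1770 /M/s, Ea3 = 41.0 kJ/mol, ΔH3 = −24.0 kJ/mol)
    first complex ⇌ loaded enzyme + first product (K4 = 0.121 M, k4 = 9.69 /s, Ea4 = 61.0 kJ/mol, ΔH4 = −41.0 kJ/mol)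
    free enzyme → unfolded enzyme (k5 = 6.63 × 10⁻⁶ /s, Ea5 = 247 kJ/mol)
    (constants at 5 °C)

* which flask leads in amount of target, in percent of the starting material charged ("all alike" within 1.5 percentage points) (Sunday's / Monday's / all alike)
* how much target is there at the end, in percent of the starting material charged: Sunday's
* how much target is there at the end, in percent of the starting material charged: Monday's

- the constants hold at 5 °C; other temperatures follow from the activation energies and enthalpies

**First instants.** Free enzyme takes up starting material, and first complex can fall back. On Sunday's flask, g, the number of captures needed per first complex that goes forward, came to 8.68. A complex that never fell back would give g of one, the zero of my scale, so this flask stood well above it.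

By the scheme, unfolding acts on free enzyme, so I priced target in free-enzyme time. I defined the budget b as the charge of free enzyme times the binding constant over the unfolding constant, both at the flask's temperature: 6.16 for Sunday's flask. With the round steady, each small amount of target spends (g + gW/w)/A of b, where A is the starting material and W the first product.

**Middle.** First product turns loaded enzyme back, which is product inhibition. I defined w as the level of first product that adds as much cost as g itself. On Sunday's flask, with second substrate held at its charge, w was 0.0156 M.

| | Sunday's | Monday's |
|---|---|---|
| half-life of free enzyme by unfolding, were the catalyst all free | 7.38 min | 29.0 h |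
| budget b | 6.16 | 587 |

**End.** Sunday's free enzyme has a half-life by that measure shorter than the hour, so in my reckoning I spent the whole of b, 6.16. Holding A at its charge gave 0.0362 M of target. Taking A at the midpoint of that conversion gave 0.0322 M, which is 29.2%.

Monday's free enzyme has a half-life by the same measure far longer than the hour, so there I counted rounds instead. On Monday's flask, with second substrate held at its charge, the catalyst spends 0.256 s of each round as loaded enzyme. A full round at the start takes 1.03 s, and that pace gives 0.0383 M of target. At the midpoint of that run a round takes 1.29 s, which gives 27.8%. My two figures stood 1.4 percentage points apart against a margin of 1.5 points, too close for my reckoning to separate them.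

The forecast gave all alike, with 27.1% for Sunday's and 27.8% for Monday's: “so the catalyst dies at about 27%, and the two flasks end within the 1.5-point band”.

Sunday's flask ended at 27.3% and Monday's at 27.9%, so they count as all alike; at 1.00 h Sunday's held 95.2% of its catalyst as unfolded enzyme, Monday's 0.987%. At my price, with w kept at its value for the charge of second substrate, Sunday's reading costs 5.57 of its budget b of 6.16. The neighbour flask, Sunday's with 4.4 × 10⁻⁵ M of free enzyme, has a budget of 24.6; its 53.5% of target costs 20.8, and it ended with 98.1% of its catalyst unfolded.

The constants were set for the occasion; the flask was simulated.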